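Numbering used: C1 = oxirane carbon bearing CH2OBz, C2 = CH–OMe, C3 = CH–OBz, C4=C5, C6 = oxirane CH. The cyclohexene is cut at C5–C6 and C1–C2: C2–C5 with the oxygen on C2 is read as furan, C1/C6 with the C1 branch as 2-bromoacrolein. One catalytic enantioselective Diels–Alder reaction forms both bonds and fixes the absolute configuration in a 7-oxanorbornene. The oxygen bridge, a temporary ring, then steers exo epoxidation of C1=C6 and is opened at C5 by anti SN2′ attack of benzoate at C3, which moves the alkene to C4=C5 and leaves the bridge oxygen on C2 for methylation.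

Key step: step 1

Assumption: 2-bromoacrolein is taken as a catalogue reagent (distilled before use), and the facial sense of the tryptophan-derived catalyst with furan is assumed to follow that known with cyclopentadiene; if it does not, the (S)-catalyst is used instead.

Step 1
Reactants: 1 furan; 2 2-bromoacrolein
Product: 3 (1S,2S,4S)-2-bromo-7-oxabicyclo[2.2.1]hept-5-ene-2-carbaldehyde (CHO exo, Br endo)
Conditions: (R)-2-butyl-4-(indol-3-ylmethyl)-3-tosyl-1,3,2-oxazaborolidin-5-one (10 mol %, from N-tosyl-(R)-tryptophan and BuB(OH)2), CH2Cl2, −78 °C; crude adduct kept cold and used at once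
Reagents that add atoms: none
Why: Concerted, Lewis-acid-accelerated normal-demand [4+2] cycloaddition: boron binds the formyl oxygen of 2, the indole ring stacks over the bound s-cis enal and closes one face, and furan adds across its C2 and C5 to the open face. The closest known reaction type is the oxazaborolidine-catalysed enantioselective Diels–Alder reaction of 2-haloacroleins with cyclic dienes, furan included. The six-membered carbocycle is closed by intermolecular suprafacial cycloaddition, which leaves the furan oxygen as a one-atom bridge (7-oxabicyclo[2.2.1]heptene). The two bridgehead carbons (the future C2 and C5) are set by the catalyst through the enal face, and the C–Br carbon by the formyl-exo transition state usual for 2-haloacroleins; this last centre is erased in step 3. The step needs enantioface control, secured by the catalyst, and suppression of cycloreversion, secured by −78 °C and cold reduction of the aldehyde; regiochemistry is no issue because furan is symmetric.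

Step 2
Reactants: 3 (1S,2S,4S)-2-bromo-7-oxabicyclo[2.2.1]hept-5-ene-2-carbaldehyde
Product: 5 (1S,2S,4S)-spiro[7-oxabicyclo[2.2.1]hept-5-ene-2,2'-oxirane] (oxirane oxygen exo), via bromohydrin 4 (not isolated)
Conditions: NaBH4, MeOH–CH2Cl2, −78 → 0 °C; then aq. NaOH (2 M), 0 °C → rt
Reagents that add atoms: none
Why: Hydride reduction of the aldehyde followed by intramolecular Williamson closure (3-exo-tet, inversion at the C–Br carbon) should give the spiro-oxirane; the configuration of the spiro carbon does not matter because step 3 makes it sp2.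

Step 3
Reactants: 5 (1S,2S,4S)-spiro[7-oxabicyclo[2.2.1]hept-5-ene-2,2'-oxirane]
Product: 6 [(1S,4R)-7-oxabicyclo[2.2.1]hepta-2,5-dien-2-yl]methanol
Conditions: LiNEt2 (2.5 equiv, from Et2NH and n-BuLi), Et2O–hexane, 0 °C → rt; H2O quench
Reagents that add atoms: none
Why: Base-mediated isomerisation of an epoxide to an allylic alcohol (syn β-elimination through a cyclic lithium amide transition state): only the ring CH2 next to the spiro carbon carries a removable hydrogen, the other neighbour being a bridgehead, so the tertiary C–O bond breaks and the C1=C6 alkene forms without creating a stereocentre.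

Step 4
Reactants: 6 [(1S,4R)-7-oxabicyclo[2.2.1]hepta-2,5-dien-2-yl]methanol
Product: 7 [(1S,2S,4R,5R)-3,8-dioxatricyclo[3.2.1.0(2,4)]oct-6-en-2-yl]methanol (oxirane exo, syn to the oxygen bridge)
Conditions: VO(acac)2 (2 mol %), t-BuOOH (1.2 equiv, in decane), CH2Cl2, 0 °C
Reagents that add atoms: tert-butyl hydroperoxide CC(C)(C)OO
Why: Hydroxyl-directed epoxidation (vanadium alkylperoxide bound to the allylic alcohol) should touch only the hydroxymethyl-bearing alkene and deliver oxygen to its exo face, the endo face being screened by the other etheno bridge, which sets both oxirane carbons cis to the oxygen bridge.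

Step 5
Reactants: 7 [(1S,2S,4R,5R)-3,8-dioxatricyclo[3.2.1.0(2,4)]oct-6-en-2-yl]methanol
Product: 8 [(1S,2S,4R,5R)-3,8-dioxatricyclo[3.2.1.0(2,4)]oct-6-en-2-yl]methyl benzoate
Conditions: BzCl, pyridine, DMAP (cat.), CH2Cl2, 0 °C
Reagents that add atoms: benzoyl chloride O=C(Cl)c1ccccc1
Why: DMAP-catalysed acylation of the primary alcohol; the oxirane and the oxygen bridge are inert to pyridine and BzCl at 0 °C and no stereocentre is touched.

Step 6
Reactants: 8 [(1S,2S,4R,5R)-3,8-dioxatricyclo[3.2.1.0(2,4)]oct-6-en-2-yl]methyl benzoate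
Product: 9 [(1S,2S,3R,6R)-3-(benzoyloxy)-2-hydroxy-7-oxabicyclo[4.1.0]hept-4-en-1-yl]methyl benzoate
Conditions: [Rh(cod)Cl]2 (2.5 mol %), (R)-1-[(S)-2-(diphenylphosphino)ferrocenyl]ethyldi-tert-butylphosphine (6 mol %; matched antipode fixed in a test run), PhCO2H (3 equiv), Et3N (0.5 equiv), THF, 60 °C
Reagents that add atoms: benzoic acid O=C(O)c1ccccc1
Why: Rhodium-catalysed ring opening of an oxabicyclic alkene (allylic SN2′ substitution): monovalent rhodium inserts with retention, from the exo face, into the bridgehead C5–O bond remote from the quaternary carbon, and benzoate attacks the π-allyl anti to the metal at C3, so the new benzoate is trans to the C2 hydroxyl and the alkene moves to C4=C5; the matched ligand antipode secures the choice of bridgehead.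

Step 7
Reactants: 9 [(1S,2S,3R,6R)-3-(benzoyloxy)-2-hydroxy-7-oxabicyclo[4.1.0]hept-4-en-1-yl]methyl benzoate
Product: 10 [(1R,2S,3R,6R)-3-(benzoyloxy)-2-methoxy-7-oxabicyclo[4.1.0]hept-4-en-1-yl]methyl benzoate (CNP0231490.2)
Conditions: MeI (excess), Ag2O, 4 Å MS, Et2O, rt, dark
Reagents that add atoms: iodomethane CI
Why: Purdie O-methylation (SN2 on MeI assisted by silver oxide) runs near neutrality, which keeps the alkoxide concentration low and so disfavours benzoate migration; the cis-epoxy alcohol cannot undergo Payne rearrangement and no stereocentre is touched.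

Compound list
1 | furan | c1ccoc1 | starting material
2 | 2-bromoacrolein (2-bromoprop-2-enal) | C=C(Br)C=O | starting material
3 | (1S,2S,4S)-2-bromo-7-oxabicyclo[2.2.1]hept-5-ene-2-carbaldehyde (CHO exo, Br endo) | O=C[C@]1(Br)C[C@H]2C=C[C@@H]1O2 | intermediate
4 | [(1S,2R,4S)-2-bromo-7-oxabicyclo[2.2.1]hept-5-en-2-yl]methanol (bromohydrin, Br endo) | OC[C@]1(Br)C[C@H]2C=C[C@@H]1O2 | intermediate (not isolated)
5 | (1S,2S,4S)-spiro[7-oxabicyclo[2.2.1]hept-5-ene-2,2'-oxirane] (oxirane oxygen exo) | C1O[C@@]12C[C@H]3C=C[C@@H]2O3 | intermediate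
6 | [(1S,4R)-7-oxabicyclo[2.2.1]hepta-2,5-dien-2-yl]methanol | OCC1=C[C@H]2C=C[C@@H]1O2 | intermediate
7 | [(1S,2S,4R,5R)-3,8-dioxatricyclo[3.2.1.0(2,4)]oct-6-en-2-yl]methanol (oxirane exo) | OC[C@@]12O[C@@H]1[C@H]3C=C[C@@H]2O3 | intermediate
8 | [(1S,2S,4R,5R)-3,8-dioxatricyclo[3.2.1.0(2,4)]oct-6-en-2-yl]methyl benzoate | O=C(OC[C@@]12O[C@@H]1[C@H]3C=C[C@@H]2O3)c1ccccc1 | intermediate
9 | [(1S,2S,3R,6R)-3-(benzoyloxy)-2-hydroxy-7-oxabicyclo[4.1.0]hept-4-en-1-yl]methyl benzoate | O[C@H]1[C@H](OC(=O)c2ccccc2)C=C[C@H]2O[C@]21COC(=O)c1ccccc1 | intermediate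
10 | [(1R,2S,3R,6R)-3-(benzoyloxy)-2-methoxy-7-oxabicyclo[4.1.0]hept-4-en-1-yl]methyl benzoate | CO[C@H]1[C@H](OC(=O)c2ccccc2)C=C[C@H]2O[C@]21COC(=O)c1ccccc1 | target

Total step count: 7. Longest linear sequence: 7 steps (1 and 2 to 10).

Steps most likely to fail

1. Step 6. The rhodium/benzoate system may attack the oxirane of 8, or the vinyl oxirane that appears in 9, instead of the bridge. It may also insert at the bridgehead next to the quaternary carbon, and the tricyclic substrate may turn over slowly. The fallback opens the bridge before any oxirane exists and makes the oxirane last, by hydroxyl-directed epoxidation of a cyclohexadienol, as in the presumed biosynthesis. It sets out from 4, isolated by stopping step 2 before the hydroxide is added. BzCl/pyridine should give [(1S,2R,4S)-2-bromo-7-oxabicyclo[2.2.1]hept-5-en-2-yl]methyl benzoate F1. The same rhodium-catalysed benzoate ring opening, now on a plain 7-oxanorbornene, should give [(1R,2S,3R)-3-(benzoyloxy)-1-bromo-2-hydroxycyclohex-4-en-1-yl]methyl benzoate F2. DBU in toluene at rt should remove HBr by anti E2 through the allylic C6–H, without ionising the hydroxyl, to give the dienol [(5R,6R)-5-(benzoyloxy)-6-hydroxycyclohexa-1,3-dien-1-yl]methyl benzoate F3. VO(acac)2/t-BuOOH should then deliver oxygen to C1=C6 cis to the C2 hydroxyl, and the route is rejoined at 9.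

2. Step 3. The amide base may metalate the oxirane CH2 or degrade the strained diene instead of effecting β-elimination. The fallback replaces the epoxide isomerisation by a dehydrogenation at the aldehyde oxidation level and sets out from 3. Zn/TMSCl (THF, 0 °C) should give, by reductive silylation, the silyl enol ether (1S,4S)-2-[(trimethylsilyloxy)methylidene]-7-oxabicyclo[2.2.1]hept-5-ene F4. Saegusa–Ito oxidation with Pd(OAc)2 in MeCN should give (1S,4R)-7-oxabicyclo[2.2.1]hepta-2,5-diene-2-carbaldehyde F5. Luche reduction (NaBH4, CeCl3·7H2O, MeOH, −78 °C) returns to the route at 6.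

3. Step 7. The benzoate may migrate from O3 to O2, or alkylation of the hindered hydroxyl may stall. The fallback installs the methyl ether while no ester is vicinal and introduces the C3 benzoate last; it sets out from 8. The rhodium catalyst of step 6 with 4-methoxybenzyl alcohol as nucleophile should give the 3-O-(4-methoxybenzyl) analogue of 9, F6. NaH/MeI (THF, 0 °C) should give its 2-O-methyl ether F7. DDQ (CH2Cl2, pH 7 buffer) should free the C3 alcohol F8. BzCl/pyridine returns to the route at 10.

Further compounds
F1 | step 6 | [(1S,2R,4S)-2-bromo-7-oxabicyclo[2.2.1]hept-5-en-2-yl]methyl benzoate | O=C(OC[C@]1(Br)C[C@H]2C=C[C@@H]1O2)c1ccccc1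
F2 | step 6 | [(1R,2S,3R)-3-(benzoyloxy)-1-bromo-2-hydroxycyclohex-4-en-1-yl]methyl benzoate | O[C@H]1[C@H](OC(=O)c2ccccc2)C=CC[C@@]1(Br)COC(=O)c1ccccc1
F3 | step 6 | [(5R,6R)-5-(benzoyloxy)-6-hydroxycyclohexa-1,3-dien-1-yl]methyl benzoate | O[C@H]1[C@H](OC(=O)c2ccccc2)C=CC=C1COC(=O)c1ccccc1
F4 | step 3 | (1S,4S)-2-[(trimethylsilyloxy)methylidene]-7-oxabicyclo[2.2.1]hept-5-ene (enol ether geometry open) | C[Si](C)(C)OC=C1C[C@H]2C=C[C@@H]1O2
F5 | step 3 | (1S,4R)-7-oxabicyclo[2.2.1]hepta-2,5-diene-2-carbaldehyde | O=CC1=C[C@H]2C=C[C@@H]1O2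
F6 | step 7 | 3-O-(4-methoxybenzyl) analogue of 9: [2-hydroxy-3-(4-methoxybenzyloxy)-7-oxabicyclo[4.1.0]hept-4-en-1-yl]methyl benzoate, configurations as in 9 | O[C@H]1[C@H](OCc2ccc(OC)cc2)C=C[C@H]2O[C@]21COC(=O)c1ccccc1
F7 | step 7 | [2-methoxy-3-(4-methoxybenzyloxy)-7-oxabicyclo[4.1.0]hept-4-en-1-yl]methyl benzoate, configurations as in 10 | CO[C@H]1[C@H](OCc2ccc(OC)cc2)C=C[C@H]2O[C@]21COC(=O)c1ccccc1
F8 | step 7 | (3-hydroxy-2-methoxy-7-oxabicyclo[4.1.0]hept-4-en-1-yl)methyl benzoate, configurations as in 10 | CO[C@H]1[C@H](O)C=C[C@H]2O[C@]21COC(=O)c1ccccc1
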